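At early times the two earlier runs cannot be told apart. Eta, with 1.3 mM of D, holds 1.6 % of Z at 3.00 h, and beta, with 7.5 mM, holds 1.5 %. At 8.00 h they read 7.3 % and 7.8 %, a gap of about the scatter of a difference, 0.71 percentage points. They part at 25.0 h, the time we are asked about.

the same everywhere: G 0.10 M; L 1.6 mM

|  | J | D | remark | time |
|---|---|---|---|---|
| eta | 0.20 M | 1.3 mM | run made earlier |  |
| beta | 0.20 M | 7.5 mM | run made earlier |  |
| west | 0.200 M | 1.00 mM |  | 25 h |
| south | 0.200 M | 1.50 mM |  | 25 h |
| north-west | 0.200 M | 2.00 mM |  | 25 h |
| south-east | 0.200 M | 3.00 mM |  | 25 h |
| north | 0.200 M | 5.00 mM |  | 25 h |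

| run | time / h | Z / % |
|---|---|---|
| eta | 3.00 | 1.6 |
| eta | 8.00 | 7.3 |
| eta | 15.0 | 17.5 |
| eta | 25.0 | 31.8 |
| beta | 3.00 | 1.5 |
| beta | 8.00 | 7.8 |
| beta | 15.0 | 17.0 |
| beta | 25.0 | 29.7 |

(scatter of a reading: 0.5 percentage points)

1. [Z] at the end for west, south, north-west, south-east, north, in this order
2. how the row runs (falls all the way / rises all the way / hardly changes / falls, then rises / rises, then falls)

- "hardly changes" means that all values lie within two and a half points (for a concentration: within two and a half percent of the largest)

We carry one quantity, the D toll, a marginal yield loss: the c_Z lost at 25.0 h per unit of c_D charged, read from eta and beta as 0.339. It is a straight line through two points, and the line is our assumption.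

Which numbers must we know well? The early readings do not enter the toll, so an error in them changes nothing. c_L and c_J stand the same in the earlier runs and the new flasks, so they drop out of the comparison. c_G turns percent into molarity, so an error in it rescales the row and leaves its shape. The eta reading enters twice, in the level and in the toll: raised by 0.5 points, it lifts our west point by 0.52 points and our north point by 0.2 points, so the line tilts about the beta reading. The slope rests on the gap between the two last readings, and the uncertainty of that gap, 0.71 points, is a third of it.

So we reckon c_Z of 31.9 mM at west and 30.5 mM at north, a fall of 4.25 % of the west value. With the toll lowered by one scatter to 0.225, the fall is 2.82 %, still outside the margin for "hardly changes". We commit to a steady fall.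

The forecast differs: 0.026 M at west, 0.036 M at north-west and 0.032 M at north, so the row rises, then falls, on the ground that “excess D probably inhibits mildly”.

The flask gives 0.0319 M, 0.0318 M, 0.0317 M, 0.0314 M and 0.0308 M, and the row falls all the way.

    G + L ⇌ L + X (K = 3.60, k = 0.230 /M/min)
    L + X ⇌ Q (K = 6.60 /M, k = 39.0 /M/min)
    J + Q → L + Z (k = 1.70 /M/min)
    G + D → E (k = 0.270 /M/min)

At the end, north holds 5.00 % of E and 0 % of D, where west holds 1.00 % of E. The toll put north at 30.5 mM, and north stands at 0.0308 M. Carried to south-east, eta's reading less the toll on the extra D gives 31.2 %, and south-east holds 31.4 % of Z.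

The data were computed with made-up constants.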